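# Proposed synthesis of (2S)-4'-O-geranylnaringenin (CNP0123225.1)

**Compound numbers used throughout.** 1 4-hydroxybenzaldehyde; 2 geranyl bromide; 3 4-(geranyloxy)benzaldehyde; 4 trans-1-methoxy-3-(trimethylsilyloxy)buta-1,3-diene; 5 aldol silyl ether (formed in the flask); 6 (S)-2-aryl-2,3-dihydro-4H-pyran-4-one; 7 its 5-iodide; 8 its 5-phenyl sulfide; 9 its 5-phenyl sulfoxide; 10 methyl acetoacetate; 11 methyl 3-(trimethylsilyloxy)but-2-enoate; 12 1-methoxy-1,3-bis(trimethylsilyloxy)buta-1,3-diene; 13 sulfinyl cycloadduct (formed in the flask); 14 bis(trimethylsilyl) flavanone (formed in the flask); 15 the target. "Geranyl" stands for (2E)-3,7-dimethylocta-2,6-dien-1-yl.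

## Analysis of the target

Compound 15 is a flavanone. Ring C (O1–C2–C3–C4(=O)–C4a–C8a) is fused through C4a–C8a to ring A, which carries hydroxyls on C5 and C7, and ring B, a 4-geranyloxyphenyl group, sits on C2. C2 is the only stereocentre and is S, so nothing else in the molecule can relay or correct it. C2 is benzylic, bonded to O1 and β to the C4 carbonyl, and a flavanone of this kind loses its configuration by reversible opening to the 2'-hydroxychalcone whenever O1 can leave as a phenoxide. The geranyl ether brings an acid-labile allylic aryl C–O bond and two trisubstituted alkenes that will not tolerate hydrogenation, peracids, strongly electrophilic halogen or sulfur reagents, carbenes or strong acids. The 5- and 7-hydroxyls would normally need protecting groups, and removing those collides with the geranyl ether. The difficulty is therefore to set C2 catalytically, to keep it, and to finish without acid- or base-heavy deprotection. The strategy rests on one feature: with ring A pared back to its C4a=C8a edge, ring C is a 2-aryl-2,3-dihydro-4H-pyran-4-one whose O1 and C2 are the carbonyl group of aldehyde 3, the retron of a hetero-Diels–Alder reaction with diene 4.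

## Retrosynthetic reasoning

**Ring A (15 to 9 and 12).** In 15 the bonds C4a–C5 and C8–C8a are cut. This removes C5–C8 with both oxygens as diene 12. The remaining ring C fragment needs a group on C4a that activates the C4a=C8a bond as a dienophile and later leaves together with the C8a hydrogen; a phenylsulfinyl group does both, which gives sulfoxide 9. These bonds are chosen because C2 and its two ring bonds stay untouched. The polarity match is unambiguous: the nucleophilic CH2 terminus of 12 must bond to C8a, the only β-carbon of the enone, so the ketene acetal carbon lands on C4a and the oxygens on C5 and C7. Ring A appears directly at the phenol oxidation level and is silylated only in passing (13, then 14), so no phenol protecting group has to be removed with acid or base. The forward reaction must achieve cycloaddition onto a vinylogous ester, syn-elimination of the sulfinyl group across C4a–C8a and loss of the C5 methoxy group.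

**Sulfur on C4a (9 to 8 to 7 to 6).** Sulfoxide 9 goes back to sulfide 8; the forward oxidation must pick sulfur over the two trisubstituted alkenes. The C4a–S bond of 8 is cut next. Direct electrophilic sulfenylation of 6 is not used, because a sulfenyl halide would not distinguish the conjugated enol ether from the geranyl alkenes. The sulfur is brought in instead as a nucleophile, by copper-catalysed coupling of an arenethiol with iodide 7. Iodide 7 comes from 6 by an α-iodination that is assisted by a nucleophilic amine at the enone and therefore selects the enone over the isolated alkenes. Two steps are spent on one C–S bond, but neither depends on the enol ether being the most nucleophilic alkene in the molecule.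

**Diene (12 to 11 to 10).** Diene 12 is cut at its two O–Si bonds and goes back through silyl enol ether 11 to ester 10. Forward, the ketone enol is silylated, then the γ-methyl group is deprotonated and the ester dienolate is silylated on oxygen.

**Ring C and C2 (6 to 3 and 4).** Dihydropyranone 6 is cut at C2–C3 and O1–C8a into aldehyde 3 and diene 4. This is the one place in the skeleton where a C=O group maps onto O1–C2. The stereocentre can therefore be made from a prochiral aldehyde carbon by an external chiral Lewis acid, in the operation that also closes ring C, and before any phenoxide exists that could reopen it. The forward reaction must discriminate the two faces of the aldehyde (attack on the Si face gives 2S). It must join the CH2 terminus of 4 to the aldehyde carbon and the aldehyde oxygen to the methoxy-bearing carbon, by way of aldol silyl ether 5, and it must leave the geranyl chain alone.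

**Geranyl ether (3 to 1 and 2).** Aldehyde 3 is cut at the aryl O–CH2 bond into phenol 1 and bromide 2. With the geranyl group in place from the start, it never has to be introduced next to the 5- and 7-hydroxyls or onto a configurationally labile free 4'-phenol.

## Alternatives that were turned down

**Alternative 1:** Ring C is cut at the C3=C4 double bond of a flav-3-ene, and the C4 carbonyl is added after ring closure. The key-step product is (S)-2-[4-(geranyloxy)phenyl]-5,7-bis(methoxymethoxy)-2H-chromene A1, which goes back to (S)-1-[4-(geranyloxy)phenyl]prop-2-en-1-yl 3,5-bis(methoxymethoxy)-2-vinylphenyl ether A2. Forward, A2 is treated with first-generation Grubbs catalyst Cl2(PCy3)2Ru=CHPh and closes to A1 with loss of the two terminal CH2 groups.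
- For: ring closure between two monosubstituted alkenes is very dependable, this catalyst is slow toward the trisubstituted geranyl alkenes, and ring A arrives complete.
- Against: C2 must exist before the key step as a carbinol carbon that is both allylic and benzylic to a p-alkoxyphenyl ring, and it must be joined to a hindered phenol oxygen with clean inversion, which invites SN1 and SN2' leakage.
- Against: A1 is a 2-aryl-2H-chromene and can open by a reversible 6π electrocyclic ring opening, which erases C2.
- Against: turning C3=C4 into C4=O needs a regioselective hydroboration–oxidation or hydration and an alcohol oxidation beside two more electron-rich alkenes, and two methoxymethyl ethers must then come off with acid next to the geranyl ether.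
- Comparison: the metathesis itself is more certain than the ring A annulation of the chosen route, and that point is conceded. The chosen strategy offers instead a C2 created by catalytic C–C bond formation on a simple aldehyde, no oxidation-state change beside the geranyl chain, no phenol protecting groups and fewer steps (eight against roughly ten).

**Alternative 2:** The C2–C3 bond is cut so that C3 becomes a carbene carbon and C2 the CH2 of a benzyl ether. The key-step product is (S)-2-[4-(geranyloxy)phenyl]-5,7-bis(tert-butyldimethylsilyloxy)chroman-4-one A3, from 2-diazo-1-{2-[4-(geranyloxy)benzyloxy]-4,6-bis(tert-butyldimethylsilyloxy)phenyl}ethan-1-one A4. Forward, Rh2(PTTL)4, its enantiomer chosen for (S)-A3, turns A4 into a rhodium carbene that inserts into one of the two enantiotopic benzylic C–H bonds.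
- For: bond, ring and stereocentre are made in one catalytic step, the C–H bond is activated by oxygen and an electron-rich arene, and the silyl ethers come off with buffered fluoride. A3 is one deprotection from 15, which is a shorter and gentler end game than that of the chosen route; this is conceded.
- Against: the ether oxygen lies five atoms from the carbene carbon, so oxonium ylide formation followed by a Stevens shift of the benzyl group to a ring-contracted five-membered product is a direct competitor.
- Against: insertion to a six-membered ring is intrinsically less favoured than to a five-membered one, and acceptor-only carbenes from diazoketones are the least enantioselective carbene class.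
- Against: the electrophilic carbene can cyclopropanate the geranyl alkenes, and A4 needs diazo-transfer or diazomethane chemistry on a hindered 2,4,6-trioxygenated aryl ketone.
- Comparison: that key step has at least two plausible wrong channels at the carbene stage, while the hetero-Diels–Alder step has only the facial question. The chosen route moves its uncertainty to a late, achiral ring A annulation that cannot damage C2.

**Alternative 3:** Ring C is disconnected at the flavone oxidation level into three components, and C2 is set afterwards by enantioselective 1,4-reduction. The key-step product is 2-[4-(geranyloxy)phenyl]-5,7-bis(methoxymethoxy)-4H-chromen-4-one A5, cut at C4a–C4, C4–C3 and O1–C2 into 2-iodo-3,5-bis(methoxymethoxy)phenol A6, carbon monoxide A8 and 1-ethynyl-4-(geranyloxy)benzene A7. Forward, A6, A8 and A7 react under PdCl2(PPh3)2 with an amine base by carbonylative Sonogashira coupling, and the phenol oxygen then closes 6-endo-dig onto the triple bond.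
- For: three bonds form in one convergent step, A5 is achiral and robust, and no stereocentre can be lost before the end. Of the four strategies this is the most reliable way to assemble the skeleton, and it is rated above the chosen route on that count.
- Against: all stereochemistry rests on an asymmetric conjugate reduction of a 5,7-dioxygenated flavone, an electron-rich and weakly electrophilic vinylogous ester.
- Against: hydrogenation-type catalysts would also attack the geranyl alkenes or C4, and hydride methods pass through the flavanone enolate, the species that expels O1 as a phenoxide and racemises C2.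
- Against: two methoxymethyl ethers again have to be removed with acid after the stereocentre is in place, and A6 costs several steps of selective protection and iodination.
- Comparison: this alternative has the better skeleton assembly and the weaker stereochemistry. The chosen strategy sets C2 first, by a reaction class with direct precedent on p-alkoxybenzaldehydes, and in a ring that has no phenoxide leaving group until the very last operation.

Key step: step 2

## Remarks on the chemistry (assumptions)

- Ligand antipode: (S)-BINOL is written on the assumption that its titanium complex directs the diene to the Si face of the aryl aldehyde (2S product). The sense is checked on the first run, and (R)-BINOL is used instead if it is the opposite; nothing else changes.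
- Compounds 9 and 13 are mixtures at sulfur (13 also at C4a, C5 and C8a). These centres are destroyed in step 8, so only C2 is specified in their SMILES.
- Compounds 11 and 12 are drawn as one double-bond isomer each. The geometry is irrelevant because both carbons end up in the aromatic ring.
- Ring positions are given in flavanone numbering. In the names of 6–9 the pyranone locants 5 and 6 correspond to C4a and C8a.

## Route

Step 1
Reactants: 1 4-hydroxybenzaldehyde; 2 geranyl bromide
Product: 3 4-(geranyloxy)benzaldehyde
Conditions: K2CO3, acetone, reflux
Reagents that add atoms: none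
Why: Williamson ether synthesis; the phenoxide of 1 displaces the primary allylic bromide at C1 (SN2), which keeps the 2E geometry and is favoured over SN2' attack and over C-alkylation under these conditions.

Step 2
Reactants: 3 4-(geranyloxy)benzaldehyde; 4 trans-1-methoxy-3-(trimethylsilyloxy)buta-1,3-diene
Product: 6 (S)-2-[4-(geranyloxy)phenyl]-2,3-dihydro-4H-pyran-4-one, via aldol silyl ether 5 (not isolated)
Conditions: (S)-BINOL (20 mol%), Ti(OiPr)4 (10 mol%), 4 Å molecular sieves, Et2O, −20 → 0 °C; then CF3CO2H (cat.), CH2Cl2, 0 °C
Reagents that add atoms: none
Why: The tetravalent titanium BINOLate binds the aldehyde oxygen of 3 and the CH2 terminus of 4 adds to the carbonyl carbon in a Mukaiyama aldol sense, forming C2–C3; silyl transfer to the aldolate oxygen gives 5 and releases the catalyst. Acid then removes the silyl group and the C2 oxygen adds to the methoxy-bearing carbon of the β-methoxy enone, forming O1–C8a, and loss of methanol gives the vinylogous ester 6. The closest known reaction type is the catalytic asymmetric hetero-Diels–Alder (aldol–cyclisation) reaction of 1-methoxy-3-silyloxydienes with aromatic aldehydes. Ring C closes by 6-endo-trig conjugate addition of the hydroxyl followed by β-elimination of methoxide. C2 is set in the aldol event by the chiral Lewis acid alone, which leaves the Si face of the bound aldehyde open; the substrate has no directing element of its own, and the later closure does not touch the C2–O bond. The step needs enantioface selectivity at the aldehyde, and the single Lewis-basic carbonyl of a flat aryl aldehyde gives one defined binding mode; the p-alkoxy group makes the aldehyde a slower electrophile, so low temperature and sieves are used to hold back the uncatalysed pathway. Regiochemistry is fixed by the polarisation of 4 (nucleophilic CH2 terminus, electrophilic methoxy-bearing carbon after the aldol). The geranyl alkenes are far less nucleophilic than the silyl enol ether, and the acid is kept catalytic and cold to spare the allylic ether.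

Step 3
Reactants: 6 (S)-2-[4-(geranyloxy)phenyl]-2,3-dihydro-4H-pyran-4-one
Product: 7 (S)-2-[4-(geranyloxy)phenyl]-5-iodo-2,3-dihydro-4H-pyran-4-one
Conditions: I2, pyridine/CH2Cl2, 0 °C → rt; aq. Na2S2O3 work-up
Reagents that add atoms: iodine, II
Why: α-Iodination of a cyclic enone with iodine and pyridine (amine-assisted iodination at the α-carbon of the push–pull enol ether, then loss of a proton); the isolated geranyl alkenes add iodine only reversibly and are returned on thiosulfate work-up, and pyridine is too weak a base to deprotonate C3, so C2 is untouched.

Step 4
Reactants: 7 (S)-2-[4-(geranyloxy)phenyl]-5-iodo-2,3-dihydro-4H-pyran-4-one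
Product: 8 (S)-2-[4-(geranyloxy)phenyl]-5-(phenylsulfanyl)-2,3-dihydro-4H-pyran-4-one
Conditions: PhSH, CuI (10 mol%), neocuproine (10 mol%), K3PO4, toluene, 80 °C
Reagents that add atoms: thiophenol, Sc1ccccc1
Why: Ullmann-type C–S coupling of a vinyl iodide with an arenethiol under monovalent copper catalysis; the α-iodoenone is an activated vinyl iodide, copper does not ionise the allylic ether or engage the alkenes, and the heterogeneous phosphate is too weak a base to deprotonate C3.

Step 5
Reactants: 8 (S)-2-[4-(geranyloxy)phenyl]-5-(phenylsulfanyl)-2,3-dihydro-4H-pyran-4-one
Product: 9 (2S)-2-[4-(geranyloxy)phenyl]-5-(phenylsulfinyl)-2,3-dihydro-4H-pyran-4-one (both epimers at sulfur)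
Conditions: NaIO4, MeOH/THF/H2O, 0 °C → rt
Reagents that add atoms: sodium periodate NaIO4, [Na+].[O-]I(=O)(=O)=O
Why: Periodate oxidation of a sulfide to the sulfoxide; periodate transfers one oxygen to sulfur and neither epoxidises alkenes nor goes on readily to the sulfone, and the uncontrolled sulfur stereocentre does not matter because sulfur is lost in step 8.

Step 6
Reactants: 10 methyl acetoacetate
Product: 11 methyl 3-(trimethylsilyloxy)but-2-enoate
Conditions: Me3SiCl, Et3N, hexane, rt
Reagents that add atoms: chlorotrimethylsilane, C[Si](C)(C)Cl
Why: O-Silylation of the enol of a β-keto ester; the conjugated silyl enol ether forms readily under amine base and is distilled.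

Step 7
Reactants: 11 methyl 3-(trimethylsilyloxy)but-2-enoate
Product: 12 1-methoxy-1,3-bis(trimethylsilyloxy)buta-1,3-diene
Conditions: LiN(iPr)2, THF, −78 °C; then Me3SiCl, −78 °C → rt
Reagents that add atoms: chlorotrimethylsilane, C[Si](C)(C)Cl
Why: γ-Deprotonation of the silyloxy crotonate gives the ester dienolate, which is silylated on oxygen; this is the standard preparation of 1-alkoxy-1,3-bis(silyloxy)dienes, and the moisture-sensitive product is used without chromatography.

Step 8
Reactants: 9 (2S)-2-[4-(geranyloxy)phenyl]-5-(phenylsulfinyl)-2,3-dihydro-4H-pyran-4-one; 12 1-methoxy-1,3-bis(trimethylsilyloxy)buta-1,3-diene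
Product: 15 (2S)-2-[4-(geranyloxy)phenyl]-5,7-dihydroxychroman-4-one (4'-O-geranylnaringenin; the target), via sulfinyl cycloadduct 13 (not isolated), via bis(trimethylsilyl) flavanone 14 (not isolated)
Conditions: toluene, 0 °C → rt, then 70 °C; then MeOH, PPTS (cat.), rt
Reagents that add atoms: none
Why: Proposed new method: the cascade of [4+2] cycloaddition (or its stepwise Michael–Claisen-type equivalent) of an electron-rich 1-alkoxy-1,3-bis(silyloxy)diene to a 2-sulfinyl enone, thermal syn-elimination of the sulfinyl group, loss of methanol and desilylation is the closest known reaction type and is established for sulfinyl quinones and 3-acceptor-substituted chromones, but not for a 5-sulfinyl-2,3-dihydro-4H-pyran-4-one; here the sulfinyl and carbonyl groups together should lower the LUMO of the C4a=C8a bond enough to offset donation from O1, the nucleophilic CH2 terminus of 12 bonds to C8a (the only β-carbon) and the ketene acetal carbon to C4a, which puts oxygen on C5 and C7; in 13 the sulfinyl group on C4a and the hydrogen on C8a are cis and eliminate as benzenesulfenic acid, the C5 ketal then ionises and C8 loses a proton to give aromatic 14, and mild methanolysis frees both phenols; C2 takes no part and no phenoxide-forming base is present, so its configuration should be carried through.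

## Compound list

1 | 4-hydroxybenzaldehyde | O=Cc1ccc(O)cc1 | starting material
2 | geranyl bromide, (2E)-1-bromo-3,7-dimethylocta-2,6-diene | CC(C)=CCC/C(C)=C/CBr | starting material
3 | 4-(geranyloxy)benzaldehyde | CC(C)=CCC/C(C)=C/COc1ccc(C=O)cc1 | intermediate
4 | trans-1-methoxy-3-(trimethylsilyloxy)buta-1,3-diene | CO/C=C/C(=C)O[Si](C)(C)C | starting material
5 | (S,E)-5-[4-(geranyloxy)phenyl]-1-methoxy-5-(trimethylsilyloxy)pent-1-en-3-one | CO/C=C/C(=O)C[C@H](O[Si](C)(C)C)c1ccc(OC/C=C(\C)CCC=C(C)C)cc1 | intermediate (not isolated)
6 | (S)-2-[4-(geranyloxy)phenyl]-2,3-dihydro-4H-pyran-4-one | O=C1C[C@@H](c2ccc(OC/C=C(\C)CCC=C(C)C)cc2)OC=C1 | intermediate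
7 | (S)-2-[4-(geranyloxy)phenyl]-5-iodo-2,3-dihydro-4H-pyran-4-one | O=C1C[C@@H](c2ccc(OC/C=C(\C)CCC=C(C)C)cc2)OC=C1I | intermediate
8 | (S)-2-[4-(geranyloxy)phenyl]-5-(phenylsulfanyl)-2,3-dihydro-4H-pyran-4-one | O=C1C[C@@H](c2ccc(OC/C=C(\C)CCC=C(C)C)cc2)OC=C1Sc1ccccc1 | intermediate
9 | (2S)-2-[4-(geranyloxy)phenyl]-5-(phenylsulfinyl)-2,3-dihydro-4H-pyran-4-one, both epimers at sulfur | O=C1C[C@@H](c2ccc(OC/C=C(\C)CCC=C(C)C)cc2)OC=C1S(=O)c1ccccc1 | intermediate
10 | methyl acetoacetate | COC(=O)CC(C)=O | starting material
11 | methyl (E)-3-(trimethylsilyloxy)but-2-enoate | COC(=O)/C=C(\C)O[Si](C)(C)C | intermediate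
12 | (1Z)-1-methoxy-1,3-bis(trimethylsilyloxy)buta-1,3-diene | CO/C(O[Si](C)(C)C)=C/C(=C)O[Si](C)(C)C | intermediate
13 | (2S)-2-[4-(geranyloxy)phenyl]-5-methoxy-4a-(phenylsulfinyl)-5,7-bis(trimethylsilyloxy)-2,3,4a,5,8,8a-hexahydro-4H-chromen-4-one, cis-fused, mixture at C4a, C5, C8a and sulfur | O=C1C[C@@H](c3ccc(OC/C=C(\C)CCC=C(C)C)cc3)OC2CC(O[Si](C)(C)C)=CC(OC)(O[Si](C)(C)C)C12S(=O)c1ccccc1 | intermediate (not isolated)
14 | (S)-2-[4-(geranyloxy)phenyl]-5,7-bis(trimethylsilyloxy)chroman-4-one | C[Si](C)(C)Oc1cc(O[Si](C)(C)C)c2C(=O)C[C@@H](c3ccc(OC/C=C(\C)CCC=C(C)C)cc3)Oc2c1 | intermediate (not isolated)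
15 | (2S)-2-[4-(geranyloxy)phenyl]-5,7-dihydroxychroman-4-one (4'-O-geranylnaringenin) | CC(C)=CCC/C(C)=C/COc1ccc([C@@H]2CC(=O)c3c(O)cc(O)cc3O2)cc1 | target

## Step count and risk

Total step count: 8. Longest linear sequence: 6 steps (steps 1, 2, 3, 4, 5 and 8, from 1 and 2). The diene branch (steps 6 and 7) joins at step 8. Steps 3, 6 and 7 are judged less exposed and are not treated separately; the detour given for step 4 would also bypass step 3.

**Step 8 (proposed new method).** The most likely failure is that the cascade stalls or diverts. Donation from O1 may slow the cycloaddition so far that diene 12 hydrolyses first. The sequence may stop after the C8–C8a bond has formed without closure of C4a–C5. Or O1 may be lost from C8a by β-elimination once the C7 enol ether is unmasked before the sulfinyl group has left.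

Fallback, by known chemistry, from 2 to 15: ring A is then taken ready-made and C2 is set by asymmetric conjugate arylation of a chromone. Bromide 2 alkylates commercial 4-hydroxyphenylboronic acid pinacol ester (K2CO3, acetone) to give 2-[4-(geranyloxy)phenyl]-4,4,5,5-tetramethyl-1,3,2-dioxaborolane F1. Commercial 5,7-dihydroxychromone is silylated (iPr3SiOSO2CF3, 2,6-lutidine, CH2Cl2) to 5,7-bis(triisopropylsilyloxy)-4H-chromen-4-one F2. Rhodium-catalysed asymmetric 1,4-addition of F1 to F2 ([Rh(OH)(cod)]2, a monovalent rhodium source, with an electron-poor chiral bisphosphine whose antipode is chosen for the 2S product, aqueous toluene, 40 °C) should give (S)-2-[4-(geranyloxy)phenyl]-5,7-bis(triisopropylsilyloxy)chroman-4-one F3. Bu4NF buffered with AcOH (THF, 0 °C) then frees 15. This gives up the order of ring construction but keeps aldehyde-free, alkene-tolerant conditions and a fluoride end game.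

**Step 2 (key step).** The most likely failure is incomplete facial selectivity, because the electron-rich aldehyde turns over slowly and the uncatalysed background reaction gains weight. A lesser risk is partial ionisation of the benzylic oxygen or of the geranyl ether during the acid closure.

Fallback, from 3 to 6: the same disconnection is run under hydrogen-bond catalysis without a metal or protic acid. Aldehyde 3 and commercial trans-1-(dimethylamino)-3-(tert-butyldimethylsilyloxy)buta-1,3-diene react in toluene at −78 → −40 °C with a 1-naphthyl TADDOL (20 mol%, antipode chosen for Si-face attack) in a concerted cycloaddition. This should give (6S)-2-(dimethylamino)-6-[4-(geranyloxy)phenyl]-4-(tert-butyldimethylsilyloxy)-3,6-dihydro-2H-pyran F4 (aminal centre not controlled). Acetyl chloride at −78 °C then converts F4 into 6.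

**Step 4.** The most likely failure is conjugate addition of the thiolate at C8a, leading to ring opening or to reductive loss of iodine, in competition with the copper cycle. Slow base-induced opening by deprotonation at C3 and departure of the vinylogous carboxylate would erode C2.

Fallback, from 6 to 8, bypassing 7: the ring is opened to an enaminone, which is nucleophilic enough to take a mild sulfenylating agent that ignores the geranyl alkenes, and is then reclosed. Pyrrolidine (MeOH, rt) should open 6 at C8a to (S,E)-5-[4-(geranyloxy)phenyl]-5-hydroxy-1-(pyrrolidin-1-yl)pent-1-en-3-one F5. N-(Phenylthio)succinimide (CH2Cl2, rt) sulfenylates its α-carbon to give (S,Z)-5-[4-(geranyloxy)phenyl]-5-hydroxy-2-(phenylsulfanyl)-1-(pyrrolidin-1-yl)pent-1-en-3-one F6. CF3CO2H (CH2Cl2, 0 °C) recloses the ring with loss of pyrrolidine to give 8. The C2–O bond is never broken in this sequence.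

**Step 5.** The most likely failure is slow oxygen transfer to the conjugated vinyl sulfide; forcing the oxidation would then bring over-oxidation to the sulfone or epoxidation of the 6,7-alkene of the geranyl chain.

Fallback, from 7 to 9, bypassing 8: the C–S bond is formed at the sulfoxide oxidation level, so no oxidant is needed. Iodide 7 is coupled with the phenylsulfenate anion released in the flask from tert-butyl 3-(phenylsulfinyl)propanoate and K3PO4, under Pd2(dba)3/Xantphos in toluene at 60 °C. The zerovalent palladium could in principle ionise the geranyl ether, but the vinyl iodide should react first. No new isolated compound arises.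

## Further compounds

F1 | step 8 | 2-[4-(geranyloxy)phenyl]-4,4,5,5-tetramethyl-1,3,2-dioxaborolane | CC(C)=CCC/C(C)=C/COc1ccc(B2OC(C)(C)C(C)(C)O2)cc1
F2 | step 8 | 5,7-bis(triisopropylsilyloxy)-4H-chromen-4-one | CC(C)[Si](Oc1cc(O[Si](C(C)C)(C(C)C)C(C)C)c2c(=O)ccoc2c1)(C(C)C)C(C)C
F3 | step 8 | (S)-2-[4-(geranyloxy)phenyl]-5,7-bis(triisopropylsilyloxy)chroman-4-one | CC(C)=CCC/C(C)=C/COc1ccc([C@@H]2CC(=O)c3c(O[Si](C(C)C)(C(C)C)C(C)C)cc(O[Si](C(C)C)(C(C)C)C(C)C)cc3O2)cc1
F4 | step 2 | (6S)-2-(dimethylamino)-6-[4-(geranyloxy)phenyl]-4-(tert-butyldimethylsilyloxy)-3,6-dihydro-2H-pyran | CN(C)C1C=C(O[Si](C)(C)C(C)(C)C)C[C@@H](c2ccc(OC/C=C(\C)CCC=C(C)C)cc2)O1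
F5 | step 4 | (S,E)-5-[4-(geranyloxy)phenyl]-5-hydroxy-1-(pyrrolidin-1-yl)pent-1-en-3-one | O=C(/C=C/N1CCCC1)C[C@H](O)c1ccc(OC/C=C(\C)CCC=C(C)C)cc1
F6 | step 4 | (S,Z)-5-[4-(geranyloxy)phenyl]-5-hydroxy-2-(phenylsulfanyl)-1-(pyrrolidin-1-yl)pent-1-en-3-one | O=C(C[C@H](O)c1ccc(OC/C=C(\C)CCC=C(C)C)cc1)/C(Sc1ccccc1)=C/N1CCCC1
F0 | step 5 | none | none
A1 | alternative 1 | (S)-2-[4-(geranyloxy)phenyl]-5,7-bis(methoxymethoxy)-2H-chromene | COCOc1cc(OCOC)c2C=C[C@@H](c3ccc(OC/C=C(\C)CCC=C(C)C)cc3)Oc2c1
A2 | alternative 1 | (S)-1-[4-(geranyloxy)phenyl]prop-2-en-1-yl 3,5-bis(methoxymethoxy)-2-vinylphenyl ether | COCOc1cc(OCOC)c(C=C)c(O[C@@H](C=C)c2ccc(OC/C=C(\C)CCC=C(C)C)cc2)c1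
A3 | alternative 2 | (S)-2-[4-(geranyloxy)phenyl]-5,7-bis(tert-butyldimethylsilyloxy)chroman-4-one | CC(C)(C)[Si](C)(C)Oc1cc(O[Si](C)(C)C(C)(C)C)c2C(=O)C[C@@H](c3ccc(OC/C=C(\C)CCC=C(C)C)cc3)Oc2c1
A4 | alternative 2 | 2-diazo-1-{2-[4-(geranyloxy)benzyloxy]-4,6-bis(tert-butyldimethylsilyloxy)phenyl}ethan-1-one | [N-]=[N+]=CC(=O)c1c(OCc2ccc(OC/C=C(\C)CCC=C(C)C)cc2)cc(O[Si](C)(C)C(C)(C)C)cc1O[Si](C)(C)C(C)(C)C
A5 | alternative 3 | 2-[4-(geranyloxy)phenyl]-5,7-bis(methoxymethoxy)-4H-chromen-4-one | COCOc1cc(OCOC)c2c(=O)cc(-c3ccc(OC/C=C(\C)CCC=C(C)C)cc3)oc2c1
A6 | alternative 3 | 2-iodo-3,5-bis(methoxymethoxy)phenol | COCOc1cc(O)c(I)c(OCOC)c1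
A7 | alternative 3 | 1-ethynyl-4-(geranyloxy)benzene | C#Cc1ccc(OC/C=C(\C)CCC=C(C)C)cc1
A8 | alternative 3 | carbon monoxide | [C-]#[O+]
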